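**Retrosynthetic overview**
- The strategy rests on ring A: a fully differentiated phloroglucinol (C5–OH, C6–prenyl, C7–O, C8–H) fused to ring C at C4a–C8a, with the prenyl group locked between the two oxygens. It is built last, by benzannulation of a pyranone-derived vinylketene with a prenyl-bearing siloxyalkyne, so the alkyne substituents fix C6 and C7.
- The benzannulation precursor, a 2-diazoacetyl-5-aryl-4-pyranone, comes from comenic acid (ring C) by Suzuki coupling at the C5 triflate with the ring-B boronate, then conversion of the C2 ester to the diazoketone.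
- Ring B comes from 4-bromophenol by 2,6-diiodination, O-methylation and two successive iodine–magnesium exchanges (prenyl, then OH). The siloxyalkyne comes from prenyl bromide and ethynyl Grignard by acetylide oxidation to the ynolate and O-silylation.
- C3 is set after the key step by Ru transfer hydrogenation with dynamic kinetic resolution to the cis-(3S,4S)-isoflavan-4-ol, followed by re-oxidation at C4. A conjugate hydride adds at C2 and would leave C3 to an uncontrolled protonation, so a plain 1,4-reduction is not used.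
- Ring order: B (bought arene), C (bought pyranone), A (step 14).

Key step: step 14

Assumption: isoflavone numbering is used (O1, C2, C3, C4, C4a, C5–C8, C8a; ring B primed); the (S,S)-TsDPEN catalyst is taken to give the (4S) alcohol by the usual aryl-ketone facial rule, and the (R,R) catalyst would be used if the sense proved opposite.

**Route**

Step 1
Reactants: 1 4-bromophenol
Product: 2 4-bromo-2,6-diiodophenol
Conditions: NIS (2.2 equiv), TsOH·H2O (10 mol%), MeCN, rt
Reagents that add atoms: N-iodosuccinimide O=C1CCC(=O)N1I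
Why: Electrophilic aromatic iodination of a phenol whose para position is blocked by bromine should place iodine at both ortho positions.

Step 2
Reactants: 2 4-bromo-2,6-diiodophenol
Product: 3 5-bromo-1,3-diiodo-2-methoxybenzene
Conditions: MeI, K2CO3, DMF, rt
Reagents that add atoms: iodomethane CI
Why: Williamson O-methylation of the acidic diiodophenoxide with a small electrophile should proceed despite the two flanking iodines.

Step 3
Reactants: 3 5-bromo-1,3-diiodo-2-methoxybenzene; 4 prenyl bromide
Product: 6 5-bromo-1-iodo-2-methoxy-3-(3-methylbut-2-en-1-yl)benzene, via arylmagnesium chloride 5 (not isolated)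
Conditions: i-PrMgCl·LiCl (1.05 equiv), THF, −40 °C; then CuBr·SMe2 (10 mol%), 4, −40 → 0 °C
Reagents that add atoms: none
Why: Iodine–magnesium exchange is far faster at C–I than at C–Br and stops after one exchange because the electron-rich aryl Grignard resists a second one, and copper-catalysed allylic substitution at the unhindered CH2 terminus of prenyl bromide (SN2 sense) should then give the linear prenyl arene.

Step 4
Reactants: 6 5-bromo-1-iodo-2-methoxy-3-(3-methylbut-2-en-1-yl)benzene
Product: 9 5-bromo-2-methoxy-3-(3-methylbut-2-en-1-yl)phenol, via arylmagnesium chloride 7 (not isolated), via dimethyl arylboronate 8 (not isolated)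
Conditions: i-PrMgCl·LiCl, THF, −20 °C; B(OMe)3, −20 °C → rt; then 30% H2O2, aq. NaOH, 0 °C
Reagents that add atoms: hydrogen peroxide OO
Why: A second iodine–magnesium exchange leaves the C–Br bond intact, and borate trapping followed by alkaline peroxide oxidation (1,2-aryl shift from boron to oxygen) should give the phenol, since nucleophilic peroxide does not epoxidise the isolated prenyl alkene.

Step 5
Reactants: 9 5-bromo-2-methoxy-3-(3-methylbut-2-en-1-yl)phenol
Product: 10 5-bromo-2-methoxy-1-(methoxymethoxy)-3-(3-methylbut-2-en-1-yl)benzene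
Conditions: MOMCl, i-Pr2NEt, CH2Cl2, 0 °C → rt
Reagents that add atoms: chloromethyl methyl ether COCCl
Why: O-alkylation of the phenol with the reactive α-chloro ether gives a MOM acetal that tolerates the base, palladium, diazomethane and light used later.

Step 6
Reactants: 10 5-bromo-2-methoxy-1-(methoxymethoxy)-3-(3-methylbut-2-en-1-yl)benzene
Product: 11 2-[4-methoxy-3-(methoxymethoxy)-5-(3-methylbut-2-en-1-yl)phenyl]-4,4,5,5-tetramethyl-1,3,2-dioxaborolane
Conditions: B2pin2, PdCl2(dppf) (3 mol%), KOAc, 1,4-dioxane, 85 °C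
Reagents that add atoms: bis(pinacolato)diboron CC1(C)OB(OC1(C)C)B1OC(C)(C)C(C)(C)O1
Why: Miyaura borylation of the aryl bromide with acetate as the mild base should proceed without touching the MOM ether or the trisubstituted alkene.

Step 7
Reactants: 12 comenic acid
Product: 13 methyl 5-hydroxy-4-oxo-4H-pyran-2-carboxylate
Conditions: MeOH, H2SO4 (cat.), reflux
Reagents that add atoms: methanol CO
Why: Fischer esterification converts the carboxylic acid while the enolic C5 hydroxyl of the pyranone stays free.

Step 8
Reactants: 13 methyl 5-hydroxy-4-oxo-4H-pyran-2-carboxylate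
Product: 14 methyl 4-oxo-5-(trifluoromethylsulfonyloxy)-4H-pyran-2-carboxylate
Conditions: Tf2O, pyridine, CH2Cl2, −10 → 0 °C
Reagents that add atoms: trifluoromethanesulfonic anhydride O=S(=O)(OS(=O)(=O)C(F)(F)F)C(F)(F)F
Why: O-sulfonylation of the acidic 5-hydroxy-4-pyranone gives an enol-type triflate, as is routine for 3-hydroxy-4-pyranones.

Step 9
Reactants: 14 methyl 4-oxo-5-(trifluoromethylsulfonyloxy)-4H-pyran-2-carboxylate; 11 2-[4-methoxy-3-(methoxymethoxy)-5-(3-methylbut-2-en-1-yl)phenyl]-4,4,5,5-tetramethyl-1,3,2-dioxaborolane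
Product: 15 methyl 5-[4-methoxy-3-(methoxymethoxy)-5-(3-methylbut-2-en-1-yl)phenyl]-4-oxo-4H-pyran-2-carboxylate
Conditions: PdCl2(dppf) (5 mol%), K3PO4, 1,4-dioxane/H2O (20:1), 80 °C
Reagents that add atoms: none
Why: Suzuki–Miyaura coupling should be facile because the electron-poor pyranone triflate undergoes oxidative addition readily, and a phosphate base with little water spares the ester and the base-sensitive pyranone ring.

Step 10
Reactants: 15 methyl 5-[4-methoxy-3-(methoxymethoxy)-5-(3-methylbut-2-en-1-yl)phenyl]-4-oxo-4H-pyran-2-carboxylate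
Product: 16 5-[4-methoxy-3-(methoxymethoxy)-5-(3-methylbut-2-en-1-yl)phenyl]-4-oxo-4H-pyran-2-carboxylic acid
Conditions: LiOH·H2O (1.2 equiv), THF/H2O (3:1), 0 °C; then 1 M HCl to pH 3, 0 °C
Reagents that add atoms: lithium hydroxide [Li+].[OH-]
Why: Saponification of this strongly activated ester at 0 °C with near-stoichiometric hydroxide should outpace conjugate attack on the pyranone, and brief cold acidification to pH 3 leaves the MOM ether intact.

Step 11
Reactants: 16 5-[4-methoxy-3-(methoxymethoxy)-5-(3-methylbut-2-en-1-yl)phenyl]-4-oxo-4H-pyran-2-carboxylic acid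
Product: 18 2-(diazoacetyl)-5-[4-methoxy-3-(methoxymethoxy)-5-(3-methylbut-2-en-1-yl)phenyl]-4H-pyran-4-one, via isobutyl carbonic mixed anhydride 17 (not isolated)
Conditions: i-BuOCOCl, Et3N, THF, −15 °C; then CH2N2 (Et2O, ca. 3 equiv), −15 → 0 °C
Reagents that add atoms: diazomethane C=[N+]=[N-]
Why: Acylation of diazomethane by a mixed carbonic anhydride (first stage of the Arndt–Eistert sequence) gives the diazoketone without liberating HCl, which would endanger the MOM ether and the prenyl alkene.

Step 12
Reactants: 4 prenyl bromide; 19 ethynylmagnesium bromide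
Product: 20 5-methylhex-4-en-1-yne
Conditions: CuBr·SMe2 (5 mol%), THF, 0 °C → rt; fractional distillation
Reagents that add atoms: none
Why: Copper-catalysed coupling of an alkynyl Grignard reagent with an allylic bromide takes place at the unhindered primary carbon and should give the skipped enyne.

Step 13
Reactants: 20 5-methylhex-4-en-1-yne
Product: 23 5-methyl-1-(triisopropylsilyloxy)hex-4-en-1-yne, via lithium acetylide 21 (not isolated), via lithium ynolate 22 (not isolated)
Conditions: n-BuLi (1.0 equiv), THF, −78 °C; LiOOt-Bu (from t-BuOOH and LiHMDS, THF, −78 °C), −78 → 0 °C; TIPSOTf, −78 → 0 °C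
Reagents that add atoms: tert-butyl hydroperoxide CC(C)(C)OO; triisopropylsilyl trifluoromethanesulfonate CC(C)[Si](OS(=O)(=O)C(F)(F)F)(C(C)C)C(C)C
Why: Electrophilic oxygen transfer from lithium tert-butyl peroxide to the lithium acetylide gives the ynolate, and the bulky triisopropylsilyl triflate silylates it on oxygen, not on carbon, to give the siloxyalkyne.

Step 14
Reactants: 18 2-(diazoacetyl)-5-[4-methoxy-3-(methoxymethoxy)-5-(3-methylbut-2-en-1-yl)phenyl]-4H-pyran-4-one; 23 5-methyl-1-(triisopropylsilyloxy)hex-4-en-1-yne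
Product: 28 5-hydroxy-3-[4-methoxy-3-(methoxymethoxy)-5-(3-methylbut-2-en-1-yl)phenyl]-6-(3-methylbut-2-en-1-yl)-7-(triisopropylsilyloxy)-4H-chromen-4-one, via pyranylketene 24 (not isolated), via cyclobutenone 25 (not isolated), via dienylketene 26 (not isolated), via cyclohexadienone tautomer 27 (not isolated)
Conditions: 23 (2 equiv), hν (365 nm LED), degassed ClCH2CH2Cl (0.05 M), rt; then 80 °C
Reagents that add atoms: none
Why: Irradiation of 18 triggers a Wolff rearrangement in which pyranone C2 migrates (creating the future C8–C8a bond) to give ketene 24, the electron-rich alkyne 23 adds to it in a regioselective [2+2] cycloaddition to give cyclobutenone 25 (future C5–C6 and C7–C8 bonds), and warming opens 25 by 4π electrocyclic cleavage to dienylketene 26. Ring A then closes by thermal 6π electrocyclisation of 26 onto pyranone C3 (forming C4a–C5, a six-membered carbocycle fused at C4a–C8a) to give 27, and enolisation to the aromatic, hydrogen-bonded C5 phenol 28 makes the sequence irreversible. This is a Danheiser benzannulation of the photochemical diazoketone type, established for vinyl, aryl and heteroaryl diazomethyl ketones with triisopropylsilyloxyalkynes, with the pyranone C2=C3 bond playing the part of the vinyl unit. No stereocentre is formed. The step needs one regiochemistry in the [2+2] event: the alkyne carbon carrying the prenyl CH2 (the nucleophilic carbon β to the silyloxy group) must bond to the electrophilic ketene carbonyl carbon, which the strong polarisation of the ynol ether secures, so that prenyl ends at C6 between O5 and O7 and the silyloxy group at C7; closure can occur only at C3 because the other neighbour of the ketene-bearing carbon is the ring oxygen. Long-wavelength light is chosen because the diazoketone absorbs there while the 4-pyranone and the isoflavone product absorb little, and the excess of 23 should suppress ketene dimerisation and acylation of the product phenol.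

Step 15
Reactants: 28 5-hydroxy-3-[4-methoxy-3-(methoxymethoxy)-5-(3-methylbut-2-en-1-yl)phenyl]-6-(3-methylbut-2-en-1-yl)-7-(triisopropylsilyloxy)-4H-chromen-4-one
Product: 29 3-[4-methoxy-3-(methoxymethoxy)-5-(3-methylbut-2-en-1-yl)phenyl]-5-(methoxymethoxy)-6-(3-methylbut-2-en-1-yl)-7-(triisopropylsilyloxy)-4H-chromen-4-one
Conditions: NaH (1.5 equiv), MOMCl (1.5 equiv), THF/DMF, 0 °C → rt
Reagents that add atoms: chloromethyl methyl ether COCCl
Why: Full deprotonation with NaH breaks the C5–OH···O=C4 hydrogen bond so that O-alkylation with MOMCl can occur, which frees the C4 carbonyl for the later reduction.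

Step 16
Reactants: 29 3-[4-methoxy-3-(methoxymethoxy)-5-(3-methylbut-2-en-1-yl)phenyl]-5-(methoxymethoxy)-6-(3-methylbut-2-en-1-yl)-7-(triisopropylsilyloxy)-4H-chromen-4-one
Product: 31 (3S,4S)-3-[4-methoxy-3-(methoxymethoxy)-5-(3-methylbut-2-en-1-yl)phenyl]-5-(methoxymethoxy)-6-(3-methylbut-2-en-1-yl)-7-(triisopropylsilyloxy)chroman-4-ol, via racemic isoflavanone 30 (not isolated)
Conditions: RuCl[(S,S)-TsDPEN](p-cymene) (5 mol%), HCO2H/Et3N (5:2), EtOAc, 40 °C
Reagents that add atoms: none
Why: Noyori–Ikariya asymmetric transfer hydrogenation first reduces the chromone C2=C3 bond in the conjugate sense to 30, whose acidic C3–H epimerises rapidly under Et3N, and the chiral Ru–H then reduces the (3S) ketone preferentially from the face that gives the 4S carbinol cis to the aryl group (dynamic kinetic resolution), so the catalyst sets C4 and, through the cis preference, C3; the prenyl alkenes are not polarised and should stay untouched.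

Step 17
Reactants: 31 (3S,4S)-3-[4-methoxy-3-(methoxymethoxy)-5-(3-methylbut-2-en-1-yl)phenyl]-5-(methoxymethoxy)-6-(3-methylbut-2-en-1-yl)-7-(triisopropylsilyloxy)chroman-4-ol
Product: 32 (3S)-3-[4-methoxy-3-(methoxymethoxy)-5-(3-methylbut-2-en-1-yl)phenyl]-5-(methoxymethoxy)-6-(3-methylbut-2-en-1-yl)-7-(triisopropylsilyloxy)chroman-4-one
Conditions: Dess–Martin periodinane (1.5 equiv), NaHCO3, CH2Cl2, 0 °C → rt
Reagents that add atoms: none
Why: Dess–Martin oxidation of the benzylic alcohol under buffered, near-neutral conditions removes the auxiliary C4 stereocentre and should leave the enolisable C3 centre (S) unchanged.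

Step 18
Reactants: 32 (3S)-3-[4-methoxy-3-(methoxymethoxy)-5-(3-methylbut-2-en-1-yl)phenyl]-5-(methoxymethoxy)-6-(3-methylbut-2-en-1-yl)-7-(triisopropylsilyloxy)chroman-4-one
Product: 34 (3S)-5,7-dihydroxy-3-[3-hydroxy-4-methoxy-5-(3-methylbut-2-en-1-yl)phenyl]-6-(3-methylbut-2-en-1-yl)chroman-4-one, via 7-hydroxy bis-MOM isoflavanone 33 (not isolated)
Conditions: TBAF/AcOH (1:1, 1.1 equiv), THF, 0 °C; then 3 M aq. HCl/MeOH (1:4), 25–35 °C
Reagents that add atoms: none
Why: Acetic-acid-buffered fluoride cleaves the activated aryl silyl ether without a basic medium that could enolise C3, and mild methanolic HCl then removes both MOM acetals by acetal exchange at a temperature low enough that the prenyl groups should not cyclise onto the neighbouring phenols and C3 should not epimerise.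

**Compound list**
1 | 4-bromophenol | Oc1ccc(Br)cc1 | starting material
2 | 4-bromo-2,6-diiodophenol | Oc1c(I)cc(Br)cc1I | intermediate
3 | 5-bromo-1,3-diiodo-2-methoxybenzene | COc1c(I)cc(Br)cc1I | intermediate
4 | prenyl bromide (1-bromo-3-methylbut-2-ene) | CC(C)=CCBr | starting material
5 | (5-bromo-3-iodo-2-methoxyphenyl)magnesium chloride | COc1c(I)cc(Br)cc1[Mg]Cl | intermediate
6 | 5-bromo-1-iodo-2-methoxy-3-(3-methylbut-2-en-1-yl)benzene | COc1c(I)cc(Br)cc1CC=C(C)C | intermediate
7 | [5-bromo-2-methoxy-3-(3-methylbut-2-en-1-yl)phenyl]magnesium chloride | COc1c([Mg]Cl)cc(Br)cc1CC=C(C)C | intermediate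
8 | dimethyl [5-bromo-2-methoxy-3-(3-methylbut-2-en-1-yl)phenyl]boronate | COB(OC)c1cc(Br)cc(CC=C(C)C)c1OC | intermediate
9 | 5-bromo-2-methoxy-3-(3-methylbut-2-en-1-yl)phenol | COc1c(O)cc(Br)cc1CC=C(C)C | intermediate
10 | 5-bromo-2-methoxy-1-(methoxymethoxy)-3-(3-methylbut-2-en-1-yl)benzene | COCOc1cc(Br)cc(CC=C(C)C)c1OC | intermediate
11 | 2-[4-methoxy-3-(methoxymethoxy)-5-(3-methylbut-2-en-1-yl)phenyl]-4,4,5,5-tetramethyl-1,3,2-dioxaborolane | COCOc1cc(B2OC(C)(C)C(C)(C)O2)cc(CC=C(C)C)c1OC | intermediate
12 | comenic acid (5-hydroxy-4-oxo-4H-pyran-2-carboxylic acid) | O=C(O)c1cc(=O)c(O)co1 | starting material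
13 | methyl 5-hydroxy-4-oxo-4H-pyran-2-carboxylate | COC(=O)c1cc(=O)c(O)co1 | intermediate
14 | methyl 4-oxo-5-(trifluoromethylsulfonyloxy)-4H-pyran-2-carboxylate | COC(=O)c1cc(=O)c(OS(=O)(=O)C(F)(F)F)co1 | intermediate
15 | methyl 5-[4-methoxy-3-(methoxymethoxy)-5-(3-methylbut-2-en-1-yl)phenyl]-4-oxo-4H-pyran-2-carboxylate | COC(=O)c1cc(=O)c(-c2cc(OCOC)c(OC)c(CC=C(C)C)c2)co1 | intermediate
16 | 5-[4-methoxy-3-(methoxymethoxy)-5-(3-methylbut-2-en-1-yl)phenyl]-4-oxo-4H-pyran-2-carboxylic acid | OC(=O)c1cc(=O)c(-c2cc(OCOC)c(OC)c(CC=C(C)C)c2)co1 | intermediate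
17 | isobutyl carbonic mixed anhydride of acid 16 | CC(C)COC(=O)OC(=O)c1cc(=O)c(-c2cc(OCOC)c(OC)c(CC=C(C)C)c2)co1 | intermediate
18 | 2-(diazoacetyl)-5-[4-methoxy-3-(methoxymethoxy)-5-(3-methylbut-2-en-1-yl)phenyl]-4H-pyran-4-one | [N-]=[N+]=CC(=O)c1cc(=O)c(-c2cc(OCOC)c(OC)c(CC=C(C)C)c2)co1 | intermediate
19 | ethynylmagnesium bromide | C#C[Mg]Br | starting material
20 | 5-methylhex-4-en-1-yne | CC(C)=CCC#C | intermediate
21 | lithium 5-methylhex-4-en-1-yn-1-ide | [Li]C#CCC=C(C)C | intermediate
22 | lithium 5-methylhex-4-en-1-yn-1-olate | [Li]OC#CCC=C(C)C | intermediate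
23 | 5-methyl-1-(triisopropylsilyloxy)hex-4-en-1-yne | CC(C)=CCC#CO[Si](C(C)C)(C(C)C)C(C)C | intermediate
24 | [5-aryl-4-oxo-4H-pyran-2-yl]ketene (aryl = 4-methoxy-3-(methoxymethoxy)-5-prenylphenyl) | O=C=Cc1cc(=O)c(-c2cc(OCOC)c(OC)c(CC=C(C)C)c2)co1 | intermediate
25 | 4-[5-aryl-4-oxo-4H-pyran-2-yl]-2-(3-methylbut-2-en-1-yl)-3-(triisopropylsilyloxy)cyclobut-2-en-1-one | O=C1C(CC=C(C)C)=C(O[Si](C(C)C)(C(C)C)C(C)C)C1c1cc(=O)c(-c2cc(OCOC)c(OC)c(CC=C(C)C)c2)co1 | intermediate
26 | dienylketene from ring opening of 25 | O=C=C(CC=C(C)C)C(O[Si](C(C)C)(C(C)C)C(C)C)=Cc1cc(=O)c(-c2cc(OCOC)c(OC)c(CC=C(C)C)c2)co1 | intermediate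
27 | 4a-H cyclohexadienone tautomer of 28 (racemic at C4a) | O=C1C(CC=C(C)C)=C(O[Si](C(C)C)(C(C)C)C(C)C)C=C2OC=C(c3cc(OCOC)c(OC)c(CC=C(C)C)c3)C(=O)C12 | intermediate
28 | 5-hydroxy-3-[4-methoxy-3-(methoxymethoxy)-5-(3-methylbut-2-en-1-yl)phenyl]-6-(3-methylbut-2-en-1-yl)-7-(triisopropylsilyloxy)-4H-chromen-4-one | COc1c(OCOC)cc(-c2coc3cc(O[Si](C(C)C)(C(C)C)C(C)C)c(CC=C(C)C)c(O)c3c2=O)cc1CC=C(C)C | intermediate
29 | 5-O-MOM ether of 28 | COc1c(OCOC)cc(-c2coc3cc(O[Si](C(C)C)(C(C)C)C(C)C)c(CC=C(C)C)c(OCOC)c3c2=O)cc1CC=C(C)C | intermediate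
30 | racemic protected isoflavanone (2,3-dihydro 29) | COc1c(OCOC)cc(C2COc3cc(O[Si](C(C)C)(C(C)C)C(C)C)c(CC=C(C)C)c(OCOC)c3C2=O)cc1CC=C(C)C | intermediate
31 | (3S,4S)-cis-isoflavan-4-ol, protected | COc1c(OCOC)cc([C@H]2COc3cc(O[Si](C(C)C)(C(C)C)C(C)C)c(CC=C(C)C)c(OCOC)c3[C@H]2O)cc1CC=C(C)C | intermediate
32 | (3S)-isoflavanone, 5-O-MOM, 7-O-TIPS, 3'-O-MOM | COc1c(OCOC)cc([C@H]2COc3cc(O[Si](C(C)C)(C(C)C)C(C)C)c(CC=C(C)C)c(OCOC)c3C2=O)cc1CC=C(C)C | intermediate
33 | (3S)-7-hydroxy-5,3'-bis(methoxymethoxy) isoflavanone | COc1c(OCOC)cc([C@H]2COc3cc(O)c(CC=C(C)C)c(OCOC)c3C2=O)cc1CC=C(C)C | intermediate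
34 | (3S)-5,7-dihydroxy-3-[3-hydroxy-4-methoxy-5-(3-methylbut-2-en-1-yl)phenyl]-6-(3-methylbut-2-en-1-yl)chroman-4-one (CNP0327275.1) | COc1c(O)cc([C@H]2COc3cc(O)c(CC=C(C)C)c(O)c3C2=O)cc1CC=C(C)C | target

**Totals**
Total steps: 18. Longest linear sequence: 14 steps (steps 1–6, 9–11, 14–18, from 4-bromophenol).

**Steps most likely to fail**

1. Step 14. The risks are competing photoreactions of the pyranone or of the product chromophore, carbene-type side reactions before the Wolff shift, and ketene oligomerisation before capture by the alkyne. The fallback generates the same ketene thermally instead of by light. It sets out from 18: silver-benzoate-catalysed Wolff rearrangement in aqueous THF (Arndt–Eistert homologation) should give [5-aryl-4-oxo-4H-pyran-2-yl]acetic acid F1, kept cold because it may decarboxylate. The Ghosez reagent (1-chloro-N,N,2-trimethylprop-1-en-1-amine) in CH2Cl2 at 0 °C should convert F1 under neutral conditions into the acid chloride F2. Slow addition of i-Pr2NEt to F2 and 23 in toluene at 80 °C should dehydrochlorinate F2 to ketene 24, where the fallback rejoins the route; 24 then passes through 25–27 to 28 in the dark.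

2. Step 16. The C4 carbonyl is electron-rich and flanked by the 5-OMOM group, so carbonyl reduction may stall at the racemic ketone, or the resolution may be incomplete, which would erode the stereochemical purity at C3. The fallback replaces the reduction/oxidation pair by an enantioselective protonation. It sets out from 29: L-Selectride in THF at −78 °C should effect conjugate reduction, and trapping the enolate with allyl chloroformate should give the allyl enol carbonate F3. Palladium-catalysed decarboxylative asymmetric protonation (Pd2(dba)3, t-Bu-PHOX ligand of the enantiomeric series that delivers 3S, Meldrum's acid as proton donor, dioxane, rt) should then give 32 directly, where the fallback rejoins the route, so step 17 is not needed.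

3. Step 13. The skipped enyne may isomerise under the basic conditions of the acetylide oxidation, the oxygen transfer may be incomplete, and the ynolate may silylate on carbon. The fallback reaches the same ynolate from an ester. It sets out from 4: alkylation of the lithium enolate of ethyl acetate (LDA, THF/DMPU, −78 °C) should give ethyl 5-methylhex-4-enoate F4. Two successive enolate brominations (LiHMDS, 1,2-dibromotetrachloroethane, −78 °C) should give ethyl 2,2-dibromo-5-methylhex-4-enoate F5. Treating F5 with t-BuLi (4 equiv, THF, −78 → 0 °C) should give, by double lithium–bromine exchange and loss of ethoxide, the lithium ynolate 22, where the fallback rejoins the route; silylation with TIPSOTf as in step 13 then gives 23.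

**Further compounds**
F1 | step 14 | {5-[4-methoxy-3-(methoxymethoxy)-5-(3-methylbut-2-en-1-yl)phenyl]-4-oxo-4H-pyran-2-yl}acetic acid | OC(=O)Cc1cc(=O)c(-c2cc(OCOC)c(OC)c(CC=C(C)C)c2)co1
F2 | step 14 | {5-[4-methoxy-3-(methoxymethoxy)-5-(3-methylbut-2-en-1-yl)phenyl]-4-oxo-4H-pyran-2-yl}acetyl chloride | ClC(=O)Cc1cc(=O)c(-c2cc(OCOC)c(OC)c(CC=C(C)C)c2)co1
F3 | step 16 | allyl enol carbonate of the protected isoflavanone (allyl 2H-chromen-4-yl carbonate) | COc1c(OCOC)cc(C2=C(OC(=O)OCC=C)c3c(OCOC)c(CC=C(C)C)c(O[Si](C(C)C)(C(C)C)C(C)C)cc3OC2)cc1CC=C(C)C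
F4 | step 13 | ethyl 5-methylhex-4-enoate | CCOC(=O)CCC=C(C)C
F5 | step 13 | ethyl 2,2-dibromo-5-methylhex-4-enoate | CCOC(=O)C(Br)(Br)CC=C(C)C
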